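A curve of [E] that goes flat invites the reading that a reagent has been used up, and the north run refutes it: at 160 s [E] stands at 0.0110 M, out of 0.0500 M of J and 0.125 M of L.

| setting | north | south | south-east | north-east | north-west |
|---|---|---|---|---|---|
| J | 0.0500 M | 0.0200 M | 0.0250 M | 0.0500 M | 0.120 M |
| L | 0.125 M | 0.0950 M | 0.125 M | 0.250 M | 0.310 M |
| time |  |  |  |  | 160 s |

- north run (time / s: [E] / M): 6.4: 0.0018; 12: 0.0027; 23: 0.0049; 44: 0.0069; 84: 0.0096; 160: 0.0110
- south run (time / s: [E] / M): 6.4: 5 × 10⁻⁴; 12: 0.0015; 23: 0.0016; 44: 0.0024; 84: 0.0035; 160: 0.0036
- south-east run (time / s: [E] / M): 6.4: 5 × 10⁻⁴; 12: 0.0012; 23: 0.0022; 44: 0.0037; 84: 0.0043; 160: 0.0051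
- north-east run (time / s: [E] / M): 6.4: 0.0017; 12: 0.0045; 23: 0.0062; 44: 0.0089; 84: 0.0124; 160: 0.0129

(each reading ± 4 × 10⁻⁴ M)

- Overall: J + L -> E.
- Constant volume, constant temperature.
- The analysis sees a species whether free or bound.
- "The second partner" is L.
- An order is taken over about fifteen percent of the charge, up and down.

* order of the initial rate in [J], near the charge of the north run, the rate being that where two percent of its J are E (one fixed amount of E, the same in the runs compared)
* order of the initial rate in [L], near the charge of the north run, the rate being that where two percent of its J are E
* E in the north-west run at 160 s, as a share of the J charged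
* which of these the readings show (the two partners rest in a complex / the substrate pairs with itself / the product binds the second partner)

The north curve reaches 0.0049 M at 23 s, a chord slope of 0.213 mM s⁻¹. Its last reading over that slope gives a turnover time (relaxation time) of 51.6 s, so 160 s counts 3.10 turnovers and, on an exponential approach, that reading lies about 4.50 % below the level. The north-east curve reaches 0.0062 M at 23 s, a chord slope of 0.270 mM s⁻¹, with a turnover time of 47.9 s and 3.34 turnovers, so its last reading also stands close to its level.

Those last readings can be compared as end ratios, [E] over the J not turned to E, bound or free: 0.282 in the north run and 0.348 in the north-east run. Doubling L raises the ratio by a factor of 1.23, where a plain J + L ⇌ E asks for twice. The ratio bends toward a ceiling, as it does when part of J rests in a complex with L, a resting state. The early readings bend too. Summed up to 44 s, the south-east run, at half the J, gives 0.466 of the north sum, an order of 1.10, and the north-east run, at twice the L, gives 1.31 of it, an order of 0.386 averaged across the doubling. At 44 s the north run holds 0.0069 M of E, which is 5.52 % of its L charge; that speaks against E binding L one to one as the source of the curb, and an order near one in J speaks against J pairing with itself.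

Write the ratio as ceiling × [L]/([L] + h), with [L] roughly the charge less E, the L held in the complex being left aside in this rough form. The two runs give h = 0.0652 M and a ceiling of 0.443. For the north-west run, the north-east share gives a first [L] of 0.279 M, so the reckoned ratio is 0.359, the end ratio of that flask, [E] at 160 s over the J not turned to E. That is a share of 26.4 %.

The forecast, judging that “A resting complex fits”, gave orders of 0.93 in J, below the value read here, and 0.5 in L, with 26 % for the north-west run and the answer the two partners rest in a complex.

The simulation gives orders of 0.98 and 0.57, 27.1 % for the north-west run, and the two partners rest in a complex.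

    J + L ⇌ E (0.1100 L mol⁻¹ s⁻¹, 0.01770 s⁻¹)
    J + L ⇌ JL, settled at all times (11.60 L mol⁻¹)

At 27.1 % the north-west end ratio is 0.372, against the 0.359 reckoned. In the scheme that ratio, at its level, is 6.21 L mol⁻¹ times free [L], divided by 1 plus 11.6 L mol⁻¹ times free [L], and that divisor is the parking of J + L as JL. The north-west run without JL proves it: its end ratio is 6.21 L mol⁻¹ times [L] of 0.238 M, which is 1.48, and E comes to 59.7 % of the J charged, against 27.1 %.

The numbers in the tables were generated by integration for an exercise; the scatter is artificial.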